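The ratio to look at first is impurity to free enzyme as charged: 1.10 in the summer flask and 1.65 in the noon run. Both lie above one, and the run with the higher ratio stopped lower, although its temperature differs too.

| flask | starting material | free enzyme | impurity | temperature | remark | time |
|---|---|---|---|---|---|---|
| summer | 0.030 M | 3 µM | 3.3 µM | 25 °C | the very flask that is asked about, followed so far |  |
| noon | 0.030 M | 2 µM | 3.3 µM | 20 °C | run made earlier |  |
| flask | 0.030 M | 3.0 µM | 3.3 µM | 25 °C |  | 3.0 h |

| summer: time / min | summer: product / % | noon: time / min | noon: product / % |
|---|---|---|---|
| 20.0 | 26.6 | 0.333 | 9.7 |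
| 40.0 | 26.7 | 0.500 | 12.9 |
| 50.0 | 27.5 | 0.833 | 15.3 |
| 80.0 | 29.5 | 1.33 | 14.4 |
| 90.0 | 26.5 | 2.50 | 14.7 |
| 120 | 29.4 | 4.00 | 15.4 |

(scatter of a reading: 1 percentage point)

- oak: change nothing and wait 3.0 h more
- cedar: at 3.0 h take out 90 % of the product then present, then wait 3.0 h
- maple: at 3.0 h raise the temperature by 15 K, then wait 3.0 h
- birch: at 3.0 h add free enzyme, 50.0 % of the amount charged, then wait 3.0 h

* product, in percent of the starting material first charged, at 3.0 h
* what to do for the largest gain in product; "none" if nothing gains more than 2 percentage points (oak / cedar / maple / birch / none)
* product present, with what was taken out counted in, in percent of the starting material first charged, after oak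
* product present, with what was taken out counted in, in percent of the starting material first charged, after birch

- product taken out counts as made
- the earlier runs were read with a standard deviation of 1 percentage point
- additions bring no volume worth counting

You can read two things from these runs. The noon run stands near 15.4 % from about 0.833 min, and the summer readings lie between 26.5 % and 29.5 % from 20.0 min onwards, with a scatter of 1 percentage point. Both stop with most of the starting material unreacted, so my own suspicion falls on the catalyst. Suppose each impurity takes one free enzyme, quickly. Then the pairing ends when free enzyme, the smaller charge, has been consumed, and the balance of the two gives what stays over: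

surplus = c(impurity) − c(free enzyme) = 3.3 µM − 3.0 µM = 0.300 µM

This surplus, the impurity still waiting once the free enzyme has been consumed, is the quantity to carry. With this value above zero, you should expect the summer flask to hold its plateau, and oak, cedar and maple to find no free enzyme to work with. Birch is different: the enzyme it adds is more than the surplus, so on this reckoning some stays free once the surplus has taken its share:

free enzyme after birch = 1.50 µM − 0.300 µM = 1.20 µM

The forecast puts the product at 28 % (27 % to 29.5 %) and 28.3 % after oak (27.2 % to 31 %). It chooses birch, with 97 % after it (40 % to 100 %), in the words “that should finish the conversion within minutes”.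

The simulation gives 27.3 % now and 27.3 % after oak. Oak, cedar and maple gain 0, 0 and 0 points, while birch gains 60 points and reaches 87.5 %.

    free enzyme → unfolded enzyme (k = 7.60 × 10⁻⁴ s⁻¹, Ea = 228 kJ mol⁻¹)
    starting material + free enzyme → product + free enzyme, rate k2*[starting material]^2.5*[free enzyme]/(1 + ([starting material]/Kh2)^2.5) (48.0 mM, k = 1.80 × 10⁶ M⁻²·⁵ s⁻¹, Ea = 13.0 kJ mol⁻¹)
    free enzyme + impurity → spent catalyst (k = 43000 M⁻¹ s⁻¹, Ea = 36.0 kJ mol⁻¹)
    (constants at 25 °C)

Part of the stop in this flask is the impurity step: without it the flask gives 93.2 % at 3.0 h, against 27.3 %. The same step is the largest single effect on the gain from birch: without that step birch gains 1.6 points, against 60 points, and with it the flask ends at 87.5 %, against the forecast's 97 %. The neighbour charged with 5.1 × 10⁻⁶ M of free enzyme turns this flask's surplus of 0.300 µM around, with 1.80 µM of enzyme beyond the impurity, or 35.3 % of its enzyme, and at 180 min it holds 35.3 % unfolded enzyme, 0 % impurity and 90.4 % product.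

The data are calculated for an exercise; noise was put on by code.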